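**Retrosynthetic overview**
- The strategy rests on the docosanoyl chain of target 9. Counting the ester carbonyl as C1, C2–C21 are unbranched methylene groups ending in the C22 methyl group, with no heteroatom, branch or stereocentre. The only ring is the phenyl ring of the benzyl ester.
- Key disconnection C5–C6: C6–C22 comes from stearic acid 4 after loss of CO2, and C1–C5 with the benzyl ester comes from monobenzyl adipate 3 after loss of CO2. The two are joined by a crossed Kolbe anodic coupling.
- Half ester 3 is made in one step from adipic acid 1 and benzyl alcohol 2 by partial Fischer esterification.
- No ring is formed at any stage; the phenyl ring arrives with 2.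

Key step: step 2

Assumption: stearic acid of high chain-length purity is used, because palmitic acid in technical grades would be carried through the electrolysis to benzyl icosanoate, a homologue that is hard to remove.

**Step 1**
Reactants: 1 adipic acid; 2 benzyl alcohol
Product: 3 monobenzyl adipate (6-(benzyloxy)-6-oxohexanoic acid)
Conditions: 1 (1.5 equiv), 2 (1.0 equiv), TsOH·H2O (cat.), toluene, reflux, Dean–Stark; then aq. NaHCO3 extraction, acidification, CH2Cl2
Reagents that add atoms: none
Why: Fischer esterification with azeotropic removal of water should give mainly the half ester when the diacid is in excess; 3 is separated from neutral dibenzyl adipate by extraction into aqueous NaHCO3 and from water-soluble adipic acid by back-extraction into CH2Cl2 after acidification.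

**Step 2**
Reactants: 3 monobenzyl adipate; 4 stearic acid
Product: 9 benzyl docosanoate, via triethylammonium stearate 5 (not isolated), via triethylammonium monobenzyl adipate 6 (not isolated), via heptadecyl radical 7 (not isolated), via 5-(benzyloxy)-5-oxopentyl radical 8 (not isolated)
Conditions: 4 (3 equiv), 3 (1 equiv), Et3N (0.1 equiv per CO2H), MeCN/H2O (19:1), smooth Pt anode and Pt cathode, undivided cell, constant current (about 0.2 A cm−2), 50 °C, polarity reversed periodically, stopped while still weakly acidic; then silica gel chromatography (hexane to hexane/EtOAc)
Reagents that add atoms: none
Why: Partial neutralisation gives carboxylates 5 and 6, which are each oxidised by one electron at the platinum anode and lose CO2 at once, so the primary radicals 7 and 8 build up close to the electrode and combine there to form the C5–C6 bond of 9. The closest known reaction type is the crossed Kolbe electrolysis of a fatty acid with an alkyl hydrogen adipate, the classical four-carbon chain extension. No ring is closed and no stereocentre is created. The selectivity needed is cross-coupling over homocoupling, which is only statistical; the threefold excess of 4 should direct most of radical 8 into the cross product, and the symmetrical by-products tetratriacontane (a hydrocarbon) and dibenzyl sebacate (a diester) differ clearly from monoester 9 in polarity. Both radicals are primary and unstabilised, so further oxidation to cations (the Hofer–Moest path) should stay minor at smooth platinum, high current density and weakly acidic pH. The benzyl ester sits four carbons from the radical centre, the alcohol-free medium rules out transesterification, and keeping free acid present until the end keeps base generated at the cathode from saponifying it.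

**Compound list**
1 | adipic acid (hexanedioic acid) | OC(=O)CCCCC(=O)O | starting material
2 | benzyl alcohol | OCc1ccccc1 | starting material
3 | monobenzyl adipate (6-(benzyloxy)-6-oxohexanoic acid) | OC(=O)CCCCC(=O)OCc1ccccc1 | intermediate
4 | stearic acid (octadecanoic acid) | CCCCCCCCCCCCCCCCCC(=O)O | starting material
5 | triethylammonium stearate | CCCCCCCCCCCCCCCCCC(=O)[O-].CC[NH+](CC)CC | intermediate
6 | triethylammonium monobenzyl adipate (triethylammonium 6-(benzyloxy)-6-oxohexanoate) | [O-]C(=O)CCCCC(=O)OCc1ccccc1.CC[NH+](CC)CC | intermediate
7 | heptadecyl radical | [CH2]CCCCCCCCCCCCCCCC | intermediate
8 | 5-(benzyloxy)-5-oxopentyl radical | [CH2]CCCC(=O)OCc1ccccc1 | intermediate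
9 | benzyl docosanoate | CCCCCCCCCCCCCCCCCCCCCC(=O)OCc1ccccc1 | target

**Total step count:** 2
**Longest linear sequence:** 2 steps (1 → 3 → 9; 2 and 4 are used as bought)

**Steps most likely to fail** (the route has only two steps, so both are listed, the riskier first)

Step 2. Radical pairing is statistical and may divert too much material into the two symmetrical dimers. Wax deposited on the anode may raise the cell voltage and shift the reaction towards two-electron oxidation. The benzyl group may also be lost through anodic attack at the benzylic position or through local base at the cathode. The fallback replaces the radical coupling by a polar, copper-catalysed sp3–sp3 coupling and moves the disconnection to C4–C5. It sets out from benzyl alcohol 2, which is acylated with 4-bromobutanoyl chloride (pyridine, CH2Cl2, 0 °C) to give benzyl 4-bromobutanoate F1. Slow addition of commercially available octadecylmagnesium chloride to F1 with catalytic Li2CuCl4 in THF/NMP at 0 °C (a Kochi-type Grignard–alkyl bromide coupling, in which substitution at the primary bromide outruns addition to the ester) should join C18 to C4. It returns to the route at target 9.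

Step 1. The esterification may run on to the diester, and acid-catalysed self-condensation of benzyl alcohol to its ether may consume the alcohol, so that the half ester is not obtained cleanly from the statistical mixture. The fallback inverts the approach: exhaustive esterification, then removal of one ester group. It sets out from adipic acid 1, which with an excess of benzyl alcohol 2 (TsOH·H2O, toluene, Dean–Stark) is driven fully to dibenzyl adipate F2. Half-saponification with one equivalent of KOH in THF/water at 0 °C should give potassium 6-(benzyloxy)-6-oxohexanoate F3. F3 stays in the aqueous phase while unreacted F2 is extracted and recycled. Acidification with HCl returns to the route at compound 3.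

**Further compounds**
F1 | step 2 | benzyl 4-bromobutanoate | BrCCCC(=O)OCc1ccccc1
F2 | step 1 | dibenzyl adipate (dibenzyl hexanedioate) | O=C(CCCCC(=O)OCc1ccccc1)OCc1ccccc1
F3 | step 1 | potassium 6-(benzyloxy)-6-oxohexanoate | [K+].[O-]C(=O)CCCCC(=O)OCc1ccccc1
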